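All runs were computed with made-up constants, and the scatter is random.

| flask | free monomer | protic impurity | initiator | remark | time |
|---|---|---|---|---|---|
| grey | 16 mM | 0.48 mM | 1 mM | run made earlier |  |
| amber | 48 mM | 0.48 mM | 1 mM | run made earlier |  |
| dawn | 24 mM | 0.480 mM | 1.0 mM |  | 12 min |
| noon | 24 mM | 0.480 mM | 4.0 mM |  | 12 min |

| grey: time / min | grey: monomer in chains / % | amber: time / min | amber: monomer in chains / % |
|---|---|---|---|
| 2.00 | 1.9 | 2.00 | 7.9 |
| 4.00 | 6.3 | 4.00 | 15.4 |
| 5.00 | 6.5 | 5.00 | 19.0 |
| 8.00 | 10.7 | 8.00 | 27.1 |

(standard deviation of a reading: 0.5 percentage points)

1. which of the two ends with the longer chains by the average number of monomer units in a chain (chains begun, living or dead) ("neither" if they lie within 10 %) (dawn / noon / neither)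
2. average number of monomer units in a chain (chains begun, living or dead) at the end, dawn
3. average number of monomer units in a chain (chains begun, living or dead) at the end, noon

- the average divides the monomer in chains by the number of chains begun, living and dead together
- the earlier runs were read with a standard deviation of 0.5 percentage points
- the earlier runs do not show the number of chains; that part of a forecast is a guess
- no earlier run changes the charge of initiator; that part of a forecast is a guess

If you begin with growth as the one process, a fixed stock of chain ends takes the same fraction of free monomer each minute at any charge. The last readings disagree: the fractional rate, ln(1/(1 − fraction in chains)) over time, is 0.0141 min⁻¹ in grey and 0.0395 min⁻¹ in amber, a ratio of 2.79 for charges in the ratio 3.00.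

So add a second process: suppose initiator vanishes quickly by a route of its own, and chain starts compete for it. The stock of chains is then made early, in proportion to the monomer charge, and growth runs on it, pseudo-first-order in free monomer. I carry the charge constant, the fractional rate divided by the charges of free monomer and initiator: from amber, 13.7 L² mol⁻² s⁻¹. Its proportionality to initiator is a guess, since no run varies the initiator.

Last comes the protic impurity, equal in both runs. A fixed debt of chains pushes the ratio above the charge ratio, but the ratio as read stands below the charge ratio, so I leave the impurity out.

My reckoning gives dawn 21.1 % in chains and noon 61.3 %. In this reckoning, chains begun go with monomer times initiator and monomer in chains with monomer times conversion, so length goes with conversion over initiator. Dawn's length is then 1.38 times noon's, beyond the margin of 10 %. The runs show no chains, so I give no absolute length.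

The forecast says dawn, with 7 for dawn and 3.7 for noon, a ratio of 1.89, and speaks of “initiation competing with protic killing”.

The flasks give dawn, with 308 for dawn and 206 for noon.

    free monomer + initiator → living end + monomer in chains (k = 0.0464 L mol⁻¹ s⁻¹)
    free monomer + living end → monomer in chains + living end, rate k2*[living end]*[free monomer] (k = 21.9 L mol⁻¹ s⁻¹)
    2 living end → dead end A (k = 3.60 L mol⁻¹ s⁻¹)
    protic impurity + free monomer → quenched substrate (k = 22.9 L mol⁻¹ s⁻¹)
    initiator → spent initiator B (k = 0.0621 s⁻¹)

In noon, the midpoint of the protic impurity's turnover lay at 1.27 s and that of the initiator's turning into spent initiator B at 0.183 min, and at the start that turning used initiator at 56 times the rate of chain starts. Afterwards in noon, with initiator at 0 %, living ends stood at 0.0509 mM after 12.0 min and 39 % of the free monomer remained. Dawn's length is 1.50 times noon's, against the reckoned 1.38. For a neighbour flask, noon charged with 14 mM of free monomer, the charge constant gives 42.5 % in chains and, scaling noon's length, 143; that flask holds 41.7 % in chains at length 146.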